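4 questions stand here: which of 3 flasks gives most product, and how much each one gives.

- the best flask by amount of product, in percent of the solid substrate charged; "all alike" if 1.5 percentage points covers them all (birch / maple / ash / all alike)
- amount of product at the end, in percent of the solid substrate charged, birch
- amount of product at the end, in percent of the solid substrate charged, maple
- amount of product at the end, in percent of the solid substrate charged, ash

| flask | solid substrate | free enzyme | temperature | remark | time |
|---|---|---|---|---|---|
| Sunday's | 0.19 M | 0.014 mol% | −5 °C | run made earlier |  |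
| Thursday's | 0.19 M | 0.022 mol% | 25 °C | run made earlier |  |
| Wednesday's | 0.38 M | 0.01 mol% | −5 °C | run made earlier |  |
| birch | 0.19 M | 0.01 mol% | 50 °C |  | 30 h |
| maple | 0.19 M | 0.01 mol% | 25 °C |  | 30 h |
| ash | 0.19 M | 0.01 mol% | 0 °C |  | 30 h |

| run | time / h | product / % | solid substrate / % |
|---|---|---|---|
| Sunday's | 20.0 | 1.7 | 54.0 |
| Sunday's | 50.0 | 4.3 | 23.7 |
| Sunday's | 120 | 10.6 | 1.7 |
| Sunday's | 288 | 25.6 | 1.0 |
| Thursday's | 8.00 | 14.9 | 76.1 |
| Thursday's | 20.0 | 43.7 | 47.3 |
| Thursday's | 40.0 | 90.5 | 2.0 |
| Thursday's | 72.0 | 96.7 | 0 |
| Wednesday's | 20.0 | 1.5 | 79.2 |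
| Wednesday's | 50.0 | 2.2 | 60.7 |
| Wednesday's | 120 | 5.6 | 50.1 |
| Wednesday's | 288 | 18.9 | 35.8 |

(each reading ± 1 percentage point)

- as a solid, counted per litre of solution: solid substrate
- reactions considered so far: free enzyme -> spent catalyst; complex <-> free enzyme + product; starting material + free enzyme <-> complex; free enzyme -> unfolded enzyme; solid substrate <-> starting material
- at the start none of the solid substrate is in solution
- what has only dissolved of solid substrate counts as not reacted

Solid has to dissolve before the enzyme can reach it, so I start from the supply. In Sunday's run the solid falls to 54.0% in 20.0 h, which gives S = 0.0230 h⁻¹. S is the supply rate, the fraction of the charge the solid gives up per hour. Over 30 h that passes about 69.0% of the charge into solution.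

Between 20.0 h and 40.0 h Thursday's product rises at 0.0234 h⁻¹ of the charge, about equal to S. So going into solution looks like the rate-limiting step there. Dividing by the loading gives a turnover of 106 h⁻¹, and maple then reaches 31.9%.

That turnover is my weak link. By difference of the readings, Thursday's run holds about 9.00% dissolved at 20.0 h, while Sunday's, colder and with less enzyme, holds about 87.7% at 120 h, ten times as much. I take Thursday's small pool as a sign that its enzyme was not full, so I read its turnover as a floor. Maple has half that enzyme, so I expect more dissolved material per enzyme. I place maple midway between floor and supply, at 50.5%.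

Sunday's late slope gives a cold turnover of 6.38 h⁻¹, so I put ash, warmer than Sunday's run, above 1.91%. Birch is hotter than the warmest run, so I set the supply figure beside it and commit to no number.

The forecast, lower than my maple figure, names maple as best, with 22% for birch, 31% for maple and 3.1% for ash, and says of birch “I guess the enzyme dies early”.

The flasks give 3.19% in birch, 44.7% in maple and 3.08% in ash, so maple is best.

    free enzyme → spent catalyst (k = 7.80 × 10⁻⁹ s⁻¹, Ea = 106 kJ mol⁻¹)
    complex ⇌ free enzyme + product (K = 0.380 M, k = 0.0770 s⁻¹, Ea = 82.0 kJ mol⁻¹, ΔH = −42.0 kJ mol⁻¹)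
    starting material + free enzyme ⇌ complex (K = 76.0 M⁻¹, k = 8.50 M⁻¹ s⁻¹, Ea = 57.0 kJ mol⁻¹, ΔH = −9.00 kJ mol⁻¹)
    free enzyme → unfolded enzyme (k = 1.90 × 10⁻⁷ s⁻¹, Ea = 237 kJ mol⁻¹)
    solid substrate ⇌ starting material, rate k5*(cs5 - [starting material]) while solid is left; crystals form when [starting material] > cs5 (solubility = 0.180 M, k = 8.60 × 10⁻⁶ s⁻¹)
    (constants at 25 °C)

In birch the solid gives up on average 0.0197 h⁻¹ of the charge, against S = 0.0230 h⁻¹, yet the binding of starting material to free enzyme has half its turnover behind it at 1.74 h, far earlier than the 30 h of the run, and by 30.0 h birch holds 56.0% as starting material with 99.9% of the catalyst as unfolded enzyme. The same flask at 35 °C gives up on average 0.0262 h⁻¹ of its solid and holds 62.8% product.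

(The earlier runs and the new flask were generated by integration with made-up constants; noise was put on by code.)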